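**Retrosynthetic overview**
1. Feature: the four methoxy groups sit on C2/C6 of ring A and C2'/C6' of ring B. These are the four carbons ortho to the bridging ether oxygen, and the para carbons C4/C4' carry the CH2CH2CO2H chains.
2. Apteniol E ⇐ its dimethyl ester (saponification) ⇐ the 2,2',6,6'-tetrabromo diaryl ether diester. The last disconnection cuts four aryl C–OMe bonds, made together by copper-catalysed methoxylation with NaOMe.
3. Tetrabromo diester ⇐ tetrabromo diacid ⇐ 4,4'-oxybis(3,5-dibromobenzaldehyde). Each CHO becomes CH2CH2CO2H by a metal-free Meldrum's acid/formate reductive condensation, so the C–Br bonds survive.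
4. Tetrabromo dialdehyde ⇐ 4,4'-oxydibenzaldehyde by fourfold bromination at the aldehyde stage, where ortho direction by the ether oxygen and meta direction by CHO point to the same four carbons. On a 4-alkyl ring the second bromine would compete for C5 (ortho to the chain, para to the first bromine), the 2,4,5-pattern typical of further bromination of diphenyl ethers.
5. No ring is formed. Both benzene rings and the hindered C–O–C bond are bought in the dialdehyde.

Key step: step 4

Remark on the chemistry: the target is achiral and its two halves are equivalent. Every step therefore acts twofold or fourfold on equivalent sites, and no stereocontrol is needed.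

**Step 1**
Reactants: 1 4,4'-oxydibenzaldehyde; 2 N-bromosuccinimide
Product: 3 4,4'-oxybis(3,5-dibromobenzaldehyde)
Conditions: NBS (4.6 equiv, in portions), conc. H2SO4, 25 → 60 °C, dark; poured on ice, filtered, recrystallised
Reagents that add atoms: N-bromosuccinimide, O=C1CCC(=O)N1Br
Why: Electrophilic aromatic bromination with protonated NBS, a system known to brominate deactivated benzaldehydes while leaving the formyl group intact, should place all four bromines at C3/C5 and C3'/C5' (aldehyde numbering), because only these carbons are both ortho to the donor ether oxygen and meta to the protonated formyl acceptor, whereas C2/C6 are ortho to the acceptor and meta to oxygen.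

**Step 2**
Reactants: 3 4,4'-oxybis(3,5-dibromobenzaldehyde); 4 Meldrum's acid (2,2-dimethyl-1,3-dioxane-4,6-dione)
Product: 7 3,3'-[oxybis(3,5-dibromo-4,1-phenylene)]dipropanoic acid, via bis-arylidene Meldrum's acid adduct 5 (not isolated), via bis-benzyl Meldrum's acid adduct 6 (not isolated)
Conditions: Meldrum's acid (2.4 equiv), HCO2H/Et3N (5:2 azeotrope), DMF co-solvent, 25 → 95 °C until CO2 evolution ends; then ice-water, aq. HCl to pH 1–2, filtration
Reagents that add atoms: Meldrum's acid, CC1(C)OC(=O)CC(=O)O1
Why: One-pot Knoevenagel condensation to 5, formate transfer reduction of this highly electrophilic arylidene to 6, and hydrolysis–decarboxylation by the water of condensation (the Meldrum's acid/triethylammonium formate synthesis of 3-arylpropanoic acids, well established for bromobenzaldehydes) should build both chains without H2 or a hydrogenation metal, so the four C–Br bonds are not touched.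

**Step 3**
Reactants: 7 3,3'-[oxybis(3,5-dibromo-4,1-phenylene)]dipropanoic acid; 8 methanol
Product: 9 dimethyl 3,3'-[oxybis(3,5-dibromo-4,1-phenylene)]dipropanoate
Conditions: MeOH, cat. H2SO4, reflux
Reagents that add atoms: methanol, CO
Why: Fischer esterification of two unhindered aliphatic acids in excess methanol is driven by mass action, leaves the aryl bromides and the diaryl ether alone, and gives a neutral, easily purified substrate whose ester alkoxide matches the nucleophile of step 4.

**Step 4**
Reactants: 9 dimethyl 3,3'-[oxybis(3,5-dibromo-4,1-phenylene)]dipropanoate; 10 sodium methoxide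
Product: 11 dimethyl 3,3'-[oxybis(3,5-dimethoxy-4,1-phenylene)]dipropanoate (apteniol E dimethyl ester)
Conditions: NaOMe (16 equiv, 30 wt % in MeOH), CuBr (0.4 equiv), MeOAc (1 equiv), DMF, 110 °C, argon, pressure tube; aq. NH4Cl/HCl work-up
Reagents that add atoms: sodium methoxide, C[O-].[Na+]
Why: Ullmann-type copper-catalysed methanolysis of aryl bromides: NaOMe and CuBr form the cuprate Na[Cu(OMe)2] of monovalent copper, which takes up each C–Br bond by oxidative addition to an aryl complex of trivalent copper and releases the aryl methyl ether by C–O reductive elimination, with NaBr as the only by-product. The closest known reactions are the conversion of 3,5-dibromo-4-hydroxybenzaldehyde into syringaldehyde and the exhaustive methoxylation of polybromoarenes with NaOMe/CuBr in DMF–MeOH, where an ester acts as co-catalyst; methyl acetate is chosen here so that no foreign alkoxide enters. No ring is closed and no stereocentre is made. The four bromides are equivalent by symmetry and each has only one ortho substituent (the ether oxygen, which may hold copper close) beside a free C–H, so no regioselectivity is asked for, only completeness, which the large excess of concentrated methoxide and about 10 mol % copper per bromide should drive. The chemoselectivity needed is exchange over hydrodebromination and over rupture of the central C–O–C unit; the second is secured by the substrate, since C4 and C4' now carry saturated chains instead of formyl groups and the ipso carbons are therefore not activated for addition–elimination by methoxide. The methyl esters match the nucleophile, so transesterification is degenerate and enolate formation stays reversible in the methanol-rich medium.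

**Step 5**
Reactants: 11 apteniol E dimethyl ester; 12 lithium hydroxide (used as the monohydrate)
Product: 14 apteniol E, via dilithium dicarboxylate 13 (not isolated)
Conditions: LiOH·H2O (6 equiv), THF/MeOH/H2O, 25 °C; then 1 M HCl to pH 2, extraction or filtration
Reagents that add atoms: lithium hydroxide, [Li+].[OH-]
Why: Saponification (acyl–oxygen cleavage by hydroxide) of two unhindered methyl esters gives dicarboxylate 13, the aryl methyl ethers and the diaryl ether being inert to LiOH at room temperature, and acidification should release the diacid.

**Compound list**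
1 | 4,4'-oxydibenzaldehyde | O=Cc1ccc(Oc2ccc(C=O)cc2)cc1 | starting material
2 | N-bromosuccinimide | O=C1CCC(=O)N1Br | starting material
3 | 4,4'-oxybis(3,5-dibromobenzaldehyde) | O=Cc1cc(Br)c(Oc2c(Br)cc(C=O)cc2Br)c(Br)c1 | intermediate
4 | Meldrum's acid (2,2-dimethyl-1,3-dioxane-4,6-dione) | CC1(C)OC(=O)CC(=O)O1 | starting material
5 | 5,5'-{oxybis[(3,5-dibromo-4,1-phenylene)methanylylidene]}bis(2,2-dimethyl-1,3-dioxane-4,6-dione) | CC1(C)OC(=O)C(=Cc2cc(Br)c(Oc3c(Br)cc(C=C4C(=O)OC(C)(C)OC4=O)cc3Br)c(Br)c2)C(=O)O1 | intermediate
6 | 5,5'-{oxybis[(3,5-dibromo-4,1-phenylene)methylene]}bis(2,2-dimethyl-1,3-dioxane-4,6-dione) | CC1(C)OC(=O)C(Cc2cc(Br)c(Oc3c(Br)cc(CC4C(=O)OC(C)(C)OC4=O)cc3Br)c(Br)c2)C(=O)O1 | intermediate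
7 | 3,3'-[oxybis(3,5-dibromo-4,1-phenylene)]dipropanoic acid | OC(=O)CCc1cc(Br)c(Oc2c(Br)cc(CCC(=O)O)cc2Br)c(Br)c1 | intermediate
8 | methanol | CO | starting material
9 | dimethyl 3,3'-[oxybis(3,5-dibromo-4,1-phenylene)]dipropanoate | COC(=O)CCc1cc(Br)c(Oc2c(Br)cc(CCC(=O)OC)cc2Br)c(Br)c1 | intermediate
10 | sodium methoxide | C[O-].[Na+] | starting material
11 | dimethyl 3,3'-[oxybis(3,5-dimethoxy-4,1-phenylene)]dipropanoate | COC(=O)CCc1cc(OC)c(Oc2c(OC)cc(CCC(=O)OC)cc2OC)c(OC)c1 | intermediate
12 | lithium hydroxide | [Li+].[OH-] | starting material
13 | dilithium 3,3'-[oxybis(3,5-dimethoxy-4,1-phenylene)]dipropanoate | COc1cc(CCC(=O)[O-])cc(OC)c1Oc1c(OC)cc(CCC(=O)[O-])cc1OC.[Li+].[Li+] | intermediate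
14 | apteniol E, 3,3'-[oxybis(3,5-dimethoxy-4,1-phenylene)]dipropanoic acid | COc1cc(CCC(=O)O)cc(OC)c1Oc1c(OC)cc(CCC(=O)O)cc1OC | target

Total step count: 5. Longest linear sequence: 5 steps (1 → 3 → 7 → 9 → 11 → 14).

**Steps most likely to fail**

**Step 4 (key step).**
- The exchange may slow down before the fourth bromide reacts, because each new methoxy group makes its ring more electron-rich.
- Copper-bound methoxide may pass on a hydride, so that bromine is replaced by hydrogen.
- Methoxide may attack an ipso carbon and break the diaryl ether.
- Part of the ester may be cleaved. This is harmless, since the crude material can be re-esterified as in step 3 or carried into step 5.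

The fallback sets out from 9 and separates aryl C–O bond formation from methylation. Palladium-catalysed hydroxylation (Pd2(dba)3, tBuXPhos, KOH, dioxane/H2O, 100 °C, argon) uses a nucleophile that has no C–H to give up as hydride. It hydrolyses both esters in the same pot and gives, after acidification, 3,3'-[oxybis(3,5-dihydroxy-4,1-phenylene)]dipropanoic acid F1. Sixfold methylation of the four phenols and two acids (MeI, K2CO3, DMF, 25–40 °C; Williamson and carboxylate alkylation) comes back to the route at 11.

**Step 1.**
- Bromination may stall after the third bromine, through deactivation and crowding around the ether oxygen.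
- The second bromine of a ring may enter para to the first.
- The formyl group may be oxidised under forcing conditions.
- Ipso attack at the formyl-bearing carbon (para to oxygen) may expel the formyl group.

The fallback sets out from 1 and moves the halogenation to an oxidation-proof substrate that tolerates a much stronger electrophile. Pinnick oxidation (NaClO2, NaH2PO4, 2-methyl-2-butene, t-BuOH/H2O) gives 4,4'-oxydibenzoic acid F2. Dibromoisocyanuric acid in conc. H2SO4 (25 → 90 °C), with the same matched ortho/meta direction, gives 4,4'-oxybis(3,5-dibromobenzoic acid) F3. BH3·THF reduction gives [oxybis(3,5-dibromo-4,1-phenylene)]dimethanol F4. MnO2 in CH2Cl2 oxidises the benzylic alcohols and comes back to the route at 3.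

**Step 2.**
- The tetrabromo dialdehyde may dissolve poorly in the formate medium.
- Hydride transfer may stay incomplete.
- While a ring carries the very strong arylidene acceptor, the ether ipso carbon is open to addition–elimination by the nucleophiles present, which would split the diaryl ether.

The fallback sets out from 3 and works under neutral, nucleophile-free conditions. Double Wittig olefination with methyl (triphenylphosphoranylidene)acetate (toluene, 60 °C) gives dimethyl (2E,2'E)-3,3'-[oxybis(3,5-dibromo-4,1-phenylene)]diacrylate F5. Homogeneous hydrogenation with RhCl(PPh3)3 (H2, 4 bar, THF/t-BuOH, 40 °C) saturates the alkenes without touching aryl bromides. This comes back to the route at 9 and bypasses 7 and step 3.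

**Further compounds**
F1 | step 4 | 3,3'-[oxybis(3,5-dihydroxy-4,1-phenylene)]dipropanoic acid | OC(=O)CCc1cc(O)c(Oc2c(O)cc(CCC(=O)O)cc2O)c(O)c1
F2 | step 1 | 4,4'-oxydibenzoic acid | OC(=O)c1ccc(Oc2ccc(C(=O)O)cc2)cc1
F3 | step 1 | 4,4'-oxybis(3,5-dibromobenzoic acid) | OC(=O)c1cc(Br)c(Oc2c(Br)cc(C(=O)O)cc2Br)c(Br)c1
F4 | step 1 | [oxybis(3,5-dibromo-4,1-phenylene)]dimethanol | OCc1cc(Br)c(Oc2c(Br)cc(CO)cc2Br)c(Br)c1
F5 | step 2 | dimethyl (2E,2'E)-3,3'-[oxybis(3,5-dibromo-4,1-phenylene)]diacrylate | COC(=O)/C=C/c1cc(Br)c(Oc2c(Br)cc(/C=C/C(=O)OC)cc2Br)c(Br)c1
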